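**Retrosynthetic overview**
1. Target 34 ⇐ bis-Boc macrocycle 33 (loss of two Boc groups) ⇐ enone 30 by the key step: the amide N–CH2 bond at the butane-1,4-diyl end closes the 20-membered ring and, in the same flask, O5–C4a closes ring B.
2. Enabling feature: O5–C4a of ring B lies β to the C3 carbonyl of ring C (a β-aryloxy ketone, i.e. phenol plus enone), and the amide nitrogen of the (Z)-acrylamide on C9b, carried as an N-Boc imide, is acidic enough to take up the enolate proton and become the nucleophile for the CH2–N bond.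
3. 30 ⇐ Saegusa oxidation of silyl enol ether 29 ⇐ Suzuki union of aryl boronate 18 with (Z)-iodoacrylamide 28 (C4–N–C3 chain from 4-aminobutanol and acrylonitrile).
4. 18 ⇐ Still–Gennari (Z)-olefination of aldehyde 10 ⇐ enantioselective Diels–Alder reaction of 2-arylacrolein 7 with 2-silyloxydiene 9 (sets C9b, builds ring C).
5. Ring order: ring A (arene) bought; ring C in step 5; ring B and the 20-membered ring together in step 17.

Key step: step 17

Remark (assumptions): rings are A (arene), B (dihydrofuran), C (cyclohexanone), with dibenzo[b,d]furan locants (C3 carbonyl, C4a–O5, quaternary C9b, C8 bearing the cinnamoyl arm). The sense of induction in step 5 is assigned by analogy with 2-methyl- and 2-bromoacrolein under this catalyst class; the (S)-catalyst would be taken if the adduct proved antipodal.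

**Step 1**
Reactants: 1 1-(5-bromo-2-hydroxyphenyl)ethan-1-one; 2 triisopropylsilyl trifluoromethanesulfonate
Product: 3 1-[5-bromo-2-(triisopropylsilyloxy)phenyl]ethan-1-one
Conditions: 2,6-lutidine, CH2Cl2, 0 °C → rt
Reagents that add atoms: triisopropylsilyl trifluoromethanesulfonate (2), CC(C)[Si](OS(=O)(=O)C(F)(F)F)(C(C)C)C(C)C
Why: O-silylation of the hydrogen-bonded phenol with a silyl triflate and a hindered base is a standard protection, and the bulky silyl ether masks the phenoxide until the key step.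

**Step 2**
Reactants: 3 1-[5-bromo-2-(triisopropylsilyloxy)phenyl]ethan-1-one; 4 methyltriphenylphosphonium bromide
Product: 5 4-bromo-2-(prop-1-en-2-yl)phenyl triisopropylsilyl ether
Conditions: KOtBu, THF, 0 °C → rt
Reagents that add atoms: methyltriphenylphosphonium bromide (4), C[P+](c1ccccc1)(c1ccccc1)c1ccccc1.[Br-]
Why: Wittig methylenation of the aryl methyl ketone with the non-stabilised ylide should give the 1,1-disubstituted alkene.

**Step 3**
Reactants: 5 4-bromo-2-(prop-1-en-2-yl)phenyl triisopropylsilyl ether; 6 selenium dioxide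
Product: 7 2-[5-bromo-2-(triisopropylsilyloxy)phenyl]prop-2-enal
Conditions: SeO2, 1,4-dioxane/H2O (30:1), 90 °C
Reagents that add atoms: selenium dioxide (6), O=[Se]=O
Why: Riley allylic oxidation (ene reaction, then [2,3]-shift) of the allylic methyl group should give the 2-arylacrolein, as is known for α-methylstyrenes.

**Step 4**
Reactants: 8 but-3-en-2-one; 2 triisopropylsilyl trifluoromethanesulfonate
Product: 9 2-(triisopropylsilyloxy)buta-1,3-diene
Conditions: Et3N, Et2O, 0 °C → rt
Reagents that add atoms: triisopropylsilyl trifluoromethanesulfonate (2), CC(C)[Si](OS(=O)(=O)C(F)(F)F)(C(C)C)C(C)C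
Why: Soft enolisation and O-silylation of methyl vinyl ketone gives the 2-silyloxydiene.

**Step 5**
Reactants: 7 2-[5-bromo-2-(triisopropylsilyloxy)phenyl]prop-2-enal; 9 2-(triisopropylsilyloxy)buta-1,3-diene
Product: 10 (1R)-1-[5-bromo-2-(triisopropylsilyloxy)phenyl]-4-(triisopropylsilyloxy)cyclohex-3-ene-1-carbaldehyde
Conditions: (R)-o-tolyl-CBS oxazaborolidine (20 mol %), HNTf2 (18 mol %), CH2Cl2, −78 °C
Reagents that add atoms: 2-(triisopropylsilyloxy)buta-1,3-diene (9), C=CC(=C)O[Si](C(C)C)(C(C)C)C(C)C
Why: In this catalytic enantioselective Diels–Alder reaction the cationic oxazaborolidine binds the formyl group and shields one face of the s-trans 2-arylacrolein while the diene adds in the para sense, which sets the quaternary stereocentre (future C9b) and places the enol ether double bond on the ring arm that becomes C4–C4a.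

**Step 6**
Reactants: 10 Diels–Alder aldehyde; 11 methyl 2-[bis(2,2,2-trifluoroethoxy)phosphoryl]acetate
Product: 12 methyl (2Z)-3-[(1S)-1-[5-bromo-2-(triisopropylsilyloxy)phenyl]-4-(triisopropylsilyloxy)cyclohex-3-en-1-yl]prop-2-enoate
Conditions: KN(SiMe3)2, 18-crown-6, THF, −78 °C
Reagents that add atoms: methyl 2-[bis(2,2,2-trifluoroethoxy)phosphoryl]acetate (11), COC(=O)CP(=O)(OCC(F)(F)F)OCC(F)(F)F
Why: The Still–Gennari variant of the Horner–Wadsworth–Emmons olefination should give the (Z)-enoate under kinetic control, also with this non-enolisable neopentylic aldehyde.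

**Step 7**
Reactants: 12 (Z)-enoate; 13 ammonia
Product: 14 (2Z)-3-[(1S)-1-[5-bromo-2-(triisopropylsilyloxy)phenyl]-4-(triisopropylsilyloxy)cyclohex-3-en-1-yl]prop-2-enamide
Conditions: AlMe3, NH3 (0.5 M in 1,4-dioxane), CH2Cl2, 0 → 40 °C
Reagents that add atoms: ammonia (13), N
Why: Weinreb aluminium-amide aminolysis (Me2AlNH2 formed in the flask) should convert the methyl ester into the primary amide without touching the silyl enol ether or the (Z)-alkene.

**Step 8**
Reactants: 14 primary (Z)-acrylamide; 15 di-tert-butyl dicarbonate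
Product: 16 tert-butyl N-[(2Z)-3-[(1S)-1-[5-bromo-2-(triisopropylsilyloxy)phenyl]-4-(triisopropylsilyloxy)cyclohex-3-en-1-yl]prop-2-enoyl]carbamate
Conditions: LiN(SiMe3)2 (2.1 equiv), THF, −78 °C; Boc2O (1.0 equiv), −78 → −30 °C; aq. NH4Cl
Reagents that add atoms: di-tert-butyl dicarbonate (15), CC(C)(C)OC(=O)OC(=O)OC(C)(C)C
Why: N-acylation of the amide anion with Boc2O should stop at the mono-Boc stage because the second equivalent of base stores the product as its unreactive imide anion, and the imide-type N–H so created is the nucleophile of the key step.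

**Step 9**
Reactants: 16 N-Boc acrylimide aryl bromide; 17 bis(pinacolato)diboron
Product: 18 aryl pinacol boronate of 16 (Bpin in place of Br)
Conditions: PdCl2(dppf) (5 mol %), KOAc, 1,4-dioxane, 80 °C
Reagents that add atoms: bis(pinacolato)diboron (17), CC1(C)OB(OC1(C)C)B1OC(C)(C)C(C)(C)O1
Why: Miyaura borylation of the unhindered, electron-rich aryl bromide; the weak acetate base leaves the silyl ethers and the (Z)-acrylimide intact.

**Step 10**
Reactants: 19 4-aminobutan-1-ol; 20 prop-2-enenitrile
Product: 21 3-[(4-hydroxybutyl)amino]propanenitrile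
Conditions: MeOH, 0 °C → rt
Reagents that add atoms: prop-2-enenitrile (20), C=CC#N
Why: Aza-Michael addition (cyanoethylation) of the primary amine gives the secondary amine that becomes the central nitrogen.

**Step 11**
Reactants: 21 3-[(4-hydroxybutyl)amino]propanenitrile; 15 di-tert-butyl dicarbonate
Product: 22 tert-butyl N-(2-cyanoethyl)-N-(4-hydroxybutyl)carbamate
Conditions: Boc2O, CH2Cl2, rt
Reagents that add atoms: di-tert-butyl dicarbonate (15), CC(C)(C)OC(=O)OC(=O)OC(C)(C)C
Why: Chemoselective N-tert-butoxycarbonylation of the secondary amine in the presence of the primary alcohol.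

**Step 12**
Reactants: 22 tert-butyl N-(2-cyanoethyl)-N-(4-hydroxybutyl)carbamate
Product: 23 tert-butyl N-(3-aminopropyl)-N-(4-hydroxybutyl)carbamate
Conditions: H2 (4 bar), Raney Ni, 7 M NH3 in MeOH, rt
Reagents that add atoms: none
Why: Catalytic hydrogenation of the nitrile to the primary amine, with ammonia suppressing secondary-amine formation and the carbamate blocking retro-Michael loss of the cyanoethyl group.

**Step 13**
Reactants: 23 tert-butyl N-(3-aminopropyl)-N-(4-hydroxybutyl)carbamate; 24 (2Z)-3-iodoprop-2-enoic acid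
Product: 25 tert-butyl N-(4-hydroxybutyl)-N-[3-[[(2Z)-3-iodoprop-2-enoyl]amino]propyl]carbamate
Conditions: EDC·HCl, HOBt, CH2Cl2, 0 °C
Reagents that add atoms: (2Z)-3-iodoprop-2-enoic acid (24), OC(=O)/C=C\I
Why: Carbodiimide amide coupling at the primary amine (the alcohol does not compete) with the pre-activated acid at low temperature should keep the (Z)-iodoalkene intact.

**Step 14**
Reactants: 25 hydroxybutyl (Z)-iodoacrylamide; 26 lithium chloride
Product: 28 tert-butyl N-(4-chlorobutyl)-N-[3-[[(2Z)-3-iodoprop-2-enoyl]amino]propyl]carbamate, via mesylate 27 (not isolated)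
Conditions: MsCl, Et3N, CH2Cl2, 0 °C; then LiCl, DMF, 50 °C
Reagents that add atoms: lithium chloride (26), [Li+].[Cl-]
Why: Mesylation and SN2 displacement by chloride install a primary chloride that is inert to the cross-coupling and is activated only later by iodide.

**Step 15**
Reactants: 18 aryl pinacol boronate; 28 (Z)-alkenyl iodide
Product: 29 seco silyl enol ether (ring C as triisopropylsilyl enol ether; aryl C8 carrying the (Z)-acrylamide chain that ends in CH2Cl)
Conditions: Pd(PPh3)4 (5 mol %), aq. K3PO4, THF, 40 °C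
Reagents that add atoms: alkenyl iodide 28, CC(C)(C)OC(=O)N(CCCNC(=O)/C=C\I)CCCCCl
Why: Suzuki–Miyaura coupling of the aryl boronate with the (Z)-alkenyl iodide proceeds with retention of alkene geometry and joins the two halves under mild base.

**Step 16**
Reactants: 29 seco silyl enol ether
Product: 30 (S)-enone (4-aryl-4-alkenylcyclohex-2-en-1-one; aryl silyl ether, N-Boc imide N–H and CH2Cl terminus in place)
Conditions: Pd(OAc)2 (1.2 equiv), MeCN, 40 °C
Reagents that add atoms: none
Why: In this Saegusa–Ito oxidation, palladation of the enol ether α-carbon and β-hydride elimination from the CH2 next to the quaternary carbon should give the enone regiospecifically, because the enol ether position was fixed in step 5.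

**Step 17**
Reactants: 30 (S)-enone
Product: 33 (4aR,9bS)-bis-Boc macrocycle (target carrying Boc on the C9b-arm amide nitrogen and on the central amine), via tricyclic chloride 31 (not isolated), via tricyclic iodide 32 (not isolated)
Conditions: CsF (1.3 equiv), Bu4NI (1 equiv), DMF (0.001 M), 50 °C; pH 7 buffer work-up
Reagents that add atoms: none
Why: Fluoride cleaves the aryl silyl ether and the phenoxide adds to C4a of the ring C enone (oxa-Michael), the enolate is protonated by the imide N–H, and the imide anion so formed displaces the primary halide at the chain terminus (chloride exchanged in the flask for iodide by Bu4NI), which forms the N–CH2 bond and closes the macrocycle. The closest known reaction types are fluoride- or base-triggered phenol oxa-Michael cyclisations to cis-hexahydrodibenzofuranones and Gabriel-type N-alkylation of imide or acyl carbamate anions used for macrocyclisation at high dilution. Ring B closes 5-exo-trig and the 20-membered ring closes by intramolecular SN2 (exo-tet) at a primary carbon. The new stereocentre C4a is controlled by C9b, since the oxygen is tethered through ring A and can reach C4a only on the face of the C9b–aryl bond, so the B/C fusion must be cis and (4aR) follows from (S)-C9b. The step needs O- rather than N-attack at C4a and N- rather than O-alkylation at the halide: the phenoxide is released directly above C4a while the hindered imide nitrogen could add only reversibly, and once ring B is closed the imide anion (N–H far more acidic than the ketone α-C–H) is the only nucleophile left, the single equivalent of base having been relayed from O to C to N. High dilution favours ring closure over oligomerisation, and the two (Z)-alkenes and the meta-bridged arene restrict the chain.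

**Step 18**
Reactants: 33 (4aR,9bS)-bis-Boc macrocycle
Product: 34 CNP0415009.2 (target)
Conditions: CF3CO2H/CH2Cl2 (1:4), 0 °C → rt; aq. NaHCO3 work-up
Reagents that add atoms: none
Why: Acidolysis removes both tert-butyl carbamates (the imide-type Boc on the amide nitrogen being the more labile), and mild basic work-up should release the free secondary amine without touching the (Z)-enamides or the β-aryloxy ketone.

**Compound list**
1 | 1-(5-bromo-2-hydroxyphenyl)ethan-1-one | CC(=O)c1cc(Br)ccc1O | starting material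
2 | triisopropylsilyl trifluoromethanesulfonate | CC(C)[Si](OS(=O)(=O)C(F)(F)F)(C(C)C)C(C)C | starting material
3 | 1-[5-bromo-2-(triisopropylsilyloxy)phenyl]ethan-1-one | CC(=O)c1cc(Br)ccc1O[Si](C(C)C)(C(C)C)C(C)C | intermediate
4 | methyltriphenylphosphonium bromide | C[P+](c1ccccc1)(c1ccccc1)c1ccccc1.[Br-] | starting material
5 | 4-bromo-2-(prop-1-en-2-yl)phenyl triisopropylsilyl ether | CC(=C)c1cc(Br)ccc1O[Si](C(C)C)(C(C)C)C(C)C | intermediate
6 | selenium dioxide | O=[Se]=O | starting material
7 | 2-[5-bromo-2-(triisopropylsilyloxy)phenyl]prop-2-enal | C=C(C=O)c1cc(Br)ccc1O[Si](C(C)C)(C(C)C)C(C)C | intermediate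
8 | but-3-en-2-one | CC(=O)C=C | starting material
9 | 2-(triisopropylsilyloxy)buta-1,3-diene | C=CC(=C)O[Si](C(C)C)(C(C)C)C(C)C | intermediate
10 | (1R)-1-[5-bromo-2-(triisopropylsilyloxy)phenyl]-4-(triisopropylsilyloxy)cyclohex-3-ene-1-carbaldehyde | CC(C)[Si](C(C)C)(C(C)C)OC1=CC[C@@](C=O)(c2cc(Br)ccc2O[Si](C(C)C)(C(C)C)C(C)C)CC1 | intermediate
11 | methyl 2-[bis(2,2,2-trifluoroethoxy)phosphoryl]acetate | COC(=O)CP(=O)(OCC(F)(F)F)OCC(F)(F)F | starting material
12 | methyl (2Z)-3-[(1S)-1-[5-bromo-2-(triisopropylsilyloxy)phenyl]-4-(triisopropylsilyloxy)cyclohex-3-en-1-yl]prop-2-enoate | CC(C)[Si](C(C)C)(C(C)C)OC1=CC[C@@](/C=C\C(=O)OC)(c2cc(Br)ccc2O[Si](C(C)C)(C(C)C)C(C)C)CC1 | intermediate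
13 | ammonia | N | starting material
14 | (2Z)-3-[(1S)-1-[5-bromo-2-(triisopropylsilyloxy)phenyl]-4-(triisopropylsilyloxy)cyclohex-3-en-1-yl]prop-2-enamide | CC(C)[Si](C(C)C)(C(C)C)OC1=CC[C@@](/C=C\C(N)=O)(c2cc(Br)ccc2O[Si](C(C)C)(C(C)C)C(C)C)CC1 | intermediate
15 | di-tert-butyl dicarbonate | CC(C)(C)OC(=O)OC(=O)OC(C)(C)C | starting material
16 | tert-butyl N-[(2Z)-3-[(1S)-1-[5-bromo-2-(triisopropylsilyloxy)phenyl]-4-(triisopropylsilyloxy)cyclohex-3-en-1-yl]prop-2-enoyl]carbamate | CC(C)[Si](C(C)C)(C(C)C)OC1=CC[C@@](/C=C\C(=O)NC(=O)OC(C)(C)C)(c2cc(Br)ccc2O[Si](C(C)C)(C(C)C)C(C)C)CC1 | intermediate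
17 | bis(pinacolato)diboron | CC1(C)OB(OC1(C)C)B1OC(C)(C)C(C)(C)O1 | starting material
18 | tert-butyl N-[(2Z)-3-[(1S)-1-[5-(4,4,5,5-tetramethyl-1,3,2-dioxaborolan-2-yl)-2-(triisopropylsilyloxy)phenyl]-4-(triisopropylsilyloxy)cyclohex-3-en-1-yl]prop-2-enoyl]carbamate | CC(C)[Si](C(C)C)(C(C)C)OC1=CC[C@@](/C=C\C(=O)NC(=O)OC(C)(C)C)(c2cc(B3OC(C)(C)C(C)(C)O3)ccc2O[Si](C(C)C)(C(C)C)C(C)C)CC1 | intermediate
19 | 4-aminobutan-1-ol | NCCCCO | starting material
20 | prop-2-enenitrile | C=CC#N | starting material
21 | 3-[(4-hydroxybutyl)amino]propanenitrile | N#CCCNCCCCO | intermediate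
22 | tert-butyl N-(2-cyanoethyl)-N-(4-hydroxybutyl)carbamate | CC(C)(C)OC(=O)N(CCC#N)CCCCO | intermediate
23 | tert-butyl N-(3-aminopropyl)-N-(4-hydroxybutyl)carbamate | CC(C)(C)OC(=O)N(CCCN)CCCCO | intermediate
24 | (2Z)-3-iodoprop-2-enoic acid | OC(=O)/C=C\I | starting material
25 | tert-butyl N-(4-hydroxybutyl)-N-[3-[[(2Z)-3-iodoprop-2-enoyl]amino]propyl]carbamate | CC(C)(C)OC(=O)N(CCCNC(=O)/C=C\I)CCCCO | intermediate
26 | lithium chloride | [Li+].[Cl-] | starting material
27 | 4-[(tert-butoxycarbonyl)[3-[[(2Z)-3-iodoprop-2-enoyl]amino]propyl]amino]butyl methanesulfonate | CC(C)(C)OC(=O)N(CCCNC(=O)/C=C\I)CCCCOS(C)(=O)=O | intermediate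
28 | tert-butyl N-(4-chlorobutyl)-N-[3-[[(2Z)-3-iodoprop-2-enoyl]amino]propyl]carbamate | CC(C)(C)OC(=O)N(CCCNC(=O)/C=C\I)CCCCCl | intermediate
29 | tert-butyl N-[(2Z)-3-[(1S)-1-[5-[(1Z)-3-[[3-[(tert-butoxycarbonyl)(4-chlorobutyl)amino]propyl]amino]-3-oxoprop-1-en-1-yl]-2-(triisopropylsilyloxy)phenyl]-4-(triisopropylsilyloxy)cyclohex-3-en-1-yl]prop-2-enoyl]carbamate | CC(C)[Si](C(C)C)(C(C)C)OC1=CC[C@@](/C=C\C(=O)NC(=O)OC(C)(C)C)(c2cc(/C=C\C(=O)NCCCN(CCCCCl)C(=O)OC(C)(C)C)ccc2O[Si](C(C)C)(C(C)C)C(C)C)CC1 | intermediate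
30 | tert-butyl N-[(2Z)-3-[(1S)-1-[5-[(1Z)-3-[[3-[(tert-butoxycarbonyl)(4-chlorobutyl)amino]propyl]amino]-3-oxoprop-1-en-1-yl]-2-(triisopropylsilyloxy)phenyl]-4-oxocyclohex-2-en-1-yl]prop-2-enoyl]carbamate | O=C1CC[C@](/C=C\C(=O)NC(=O)OC(C)(C)C)(c2cc(/C=C\C(=O)NCCCN(CCCCCl)C(=O)OC(C)(C)C)ccc2O[Si](C(C)C)(C(C)C)C(C)C)C=C1 | intermediate
31 | tert-butyl N-[(2Z)-3-[(4aR,9bS)-8-[(1Z)-3-[[3-[(tert-butoxycarbonyl)(4-chlorobutyl)amino]propyl]amino]-3-oxoprop-1-en-1-yl]-3-oxo-1,2,4,4a-tetrahydrodibenzo[b,d]furan-9b(3H)-yl]prop-2-enoyl]carbamate (cis-fused) | O=C1CC[C@]2(/C=C\C(=O)NC(=O)OC(C)(C)C)c3cc(/C=C\C(=O)NCCCN(CCCCCl)C(=O)OC(C)(C)C)ccc3O[C@@H]2C1 | intermediate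
32 | iodo analogue of 31 (CH2I in place of CH2Cl) | O=C1CC[C@]2(/C=C\C(=O)NC(=O)OC(C)(C)C)c3cc(/C=C\C(=O)NCCCN(CCCCI)C(=O)OC(C)(C)C)ccc3O[C@@H]2C1 | intermediate
33 | (4aR,9bS)-bis-Boc macrocycle: the target with tert-butoxycarbonyl groups on the amide nitrogen of the C9b arm and on the central amine | O=C1CC[C@]23/C=C\C(=O)N(C(=O)OC(C)(C)C)CCCCN(C(=O)OC(C)(C)C)CCCNC(=O)/C=C\c4ccc(c2c4)O[C@@H]3C1 | intermediate
34 | CNP0415009.2: (4aR,9bS)-cis-fused tetrahydrodibenzofuran-3-one whose C9b and C8 are bridged by (Z)-CH=CH–CO–NH–(CH2)4–NH–(CH2)3–NH–CO–CH=CH-(Z) (20-membered ring) | O=C1CC[C@]23/C=C\C(=O)NCCCCNCCCNC(=O)/C=C\c4ccc(c2c4)O[C@@H]3C1 | target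

**Totals and risks**
Total steps: 18. Longest linear sequence: 12 steps (steps 1, 2, 3, 5, 6, 7, 8, 9, 15, 16, 17, 18, from compound 1).

Most likely to fail, step 17: conjugate addition of the imide nitrogen to the enone could compete with furan closure, a phenoxide regenerated by retro-oxa-Michael could be alkylated at oxygen, or intermolecular alkylation could outrun ring closure. The fallback sets out from 30 and separates the events under conditions where neither a phenoxide nor an enone meets the alkylating terminus. HF·pyridine in THF/pyridine followed by catalytic PPTS should give the tricyclic chloride 31, now isolated. 1,2-Bis(trimethylsilyloxy)ethane with catalytic Me3SiOTf at −78 °C should then mask the ketone as the dioxolane F1. Cs2CO3 and Bu4NI in DMF (0.001 M, 60 °C) should close the ring by N-alkylation to the macrocyclic ketal F2. CF3CO2H/H2O removes both Boc groups and the ketal, and the route is rejoined at 34.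

Second, step 5: facial discrimination of the ortho-silyloxyaryl acrolein by the catalyst may be poor, or the dienophile may dimerise faster than the catalysed cycloaddition. The fallback sets out from 7 and 9 and sets the stereocentre by desymmetrisation instead. A thermal Diels–Alder reaction (toluene, 80 °C) gives the racemic adduct F3, and aqueous HCl in THF hydrolyses the enol ether to the achiral keto aldehyde F4. Still–Gennari olefination with 11 gives the achiral keto (Z)-enoate F5. Enantiotopic-group-selective deprotonation with lithium bis[(R)-1-phenylethyl]amide and LiCl in THF at −100 °C (antipode of the base chosen to match), then trapping with 2, gives the silyl enol ether, and the route is rejoined at 12.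

Third, step 16: palladation of the hindered triisopropylsilyl enol ether may be sluggish in a substrate rich in Lewis-basic groups, with alkene isomerisation over long reaction times. The fallback sets out from 29. PhSeCl in CH2Cl2 at −78 °C selenenylates the enol ether α-carbon to give the α-phenylselanyl ketone F6 (epimers), and H2O2/pyridine at 0 °C effects selenoxide syn-elimination towards the only available β-hydrogens, which rejoins the route at 30.

**Further compounds**
F1 | step 17 | ethylene ketal of 31 (C3 carbonyl as 1,3-dioxolane, (4aR,9bS)) | O1CCOC12CC[C@]3(/C=C\C(=O)NC(=O)OC(C)(C)C)c4cc(/C=C\C(=O)NCCCN(CCCCCl)C(=O)OC(C)(C)C)ccc4O[C@@H]3C2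
F2 | step 17 | ethylene ketal of 33 (bis-Boc macrocycle with C3 as 1,3-dioxolane) | O1CCOC12CC[C@]34/C=C\C(=O)N(C(=O)OC(C)(C)C)CCCCN(C(=O)OC(C)(C)C)CCCNC(=O)/C=C\c5ccc(c3c5)O[C@@H]4C2
F3 | step 5 | racemic 1-[5-bromo-2-(triisopropylsilyloxy)phenyl]-4-(triisopropylsilyloxy)cyclohex-3-ene-1-carbaldehyde | CC(C)[Si](C(C)C)(C(C)C)OC1=CCC(C=O)(c2cc(Br)ccc2O[Si](C(C)C)(C(C)C)C(C)C)CC1
F4 | step 5 | 1-[5-bromo-2-(triisopropylsilyloxy)phenyl]-4-oxocyclohexane-1-carbaldehyde | O=CC1(c2cc(Br)ccc2O[Si](C(C)C)(C(C)C)C(C)C)CCC(=O)CC1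
F5 | step 5 | methyl (2Z)-3-[1-[5-bromo-2-(triisopropylsilyloxy)phenyl]-4-oxocyclohexyl]prop-2-enoate | COC(=O)/C=C\C1(c2cc(Br)ccc2O[Si](C(C)C)(C(C)C)C(C)C)CCC(=O)CC1
F6 | step 16 | 2-(phenylselanyl) ketone from 29 (ring C ketone with SePh on the α-carbon of the arm leading to C4a, epimers at that carbon) | O=C1CC[C@](/C=C\C(=O)NC(=O)OC(C)(C)C)(c2cc(/C=C\C(=O)NCCCN(CCCCCl)C(=O)OC(C)(C)C)ccc2O[Si](C(C)C)(C(C)C)C(C)C)CC1[Se]c1ccccc1
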